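The readings were computed with made-up constants; noise was put on by code.

In a closed, stirred vessel at 60 °C the gamma flask has been followed up to the moment when we must act on it, and the delta run stands beside it.

| setting | gamma | delta | flask |
|---|---|---|---|
| starting material | 0.030 M | 0.030 M | 0.030 M |
| second substrate | 0.030 M | 0.030 M | 0.0300 M |
| free catalyst | 0.15 mM | 0.10 mM | 0.15 mM |
| temperature | 60 °C | 45 °C | 60 °C |
| remark | the very flask that is asked about, followed so far | run made earlier |  |
| time |  |  | 5.0 h |

- gamma (time / h: target / %): 0.417: 23.7; 0.833: 34.7; 1.33: 43.4; 2.50: 53.5; 5.00: 57.2
- delta (time / min: target / %): 8.00: 1.7; 20.0: 4.1; 40.0: 8.3; 60.0: 11.3; 80.0: 18.1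

(each reading ± 1 percentage point)

- removed target is counted in
- candidate steps: catalyst intermediate A -> free catalyst + target; second substrate + free catalyst <-> catalyst intermediate B; starting material + free catalyst <-> catalyst intermediate A; catalyst intermediate B -> spent catalyst; catalyst intermediate B -> free catalyst + second product
- additions bring no volume worth counting

- larch: at 5.0 h raise the temperature by 15 K, then wait 5.0 h
- ash: at 5.0 h add free catalyst, 50.0 % of the amount charged, then wait 5.0 h
- oak: at 5.0 h take out 90 % of the target then present, then wait 5.0 h
- cedar: change nothing and wait 5.0 h more

* target, in percent of the starting material first charged, at 5.0 h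
* the option that brings most further target ("none" if no option brings more than 2 percentage points) (larch / ash / oak / cedar / none)
* target present, with what was taken out counted in, in percent of the starting material first charged, after larch
* target present, with what was taken out counted in, in percent of the starting material first charged, after ash

We draw the gamma curve first. Target appears at 0.568 /h, as a fraction of the charge, over the first 0.417 h. The knee lies between 1.33 h and 2.50 h, where the climb is 0.0863 /h, and after it the climb is 0.0148 /h, into a level near 57.2 %.

The catalyst charge is 0.500 % of the starting material, so we take whatever is not target to be starting material, and we follow the logarithm of charged over present [starting material]. Our zero of the scale is a catalyst that stays whole, with a rate that we take as first order in [starting material], that is pseudo-first-order: on that assumption this logarithm climbs in a straight line. In the gamma flask its slope is 0.649 /h at first and 0.0332 /h at last, a fall by a factor of 19.5, while 42.8 % of the starting material still stands. So we read the flattening as the fading of the catalyst.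

In the gamma flask the logarithm has reached 0.849 at 5.00 h, and it had reached 0.426, half of that, by 0.833 h. Dividing by the gamma charge of free catalyst gives 5.66 /mM. This is the reach, the logarithm that each unit of free catalyst charged delivers before it is spent, taken at 60 °C with [second substrate] near its charge.

If the halving keeps that pace, the catalyst still alive is worth 0.57 percentage points, less than the 2 points asked for. We give that to cedar, to oak, whose target forms by a step that the candidate list writes as one-way, and to larch, which adds no catalyst, so we put larch near 57.8 %. Ash adds 0.424 to the logarithm, which gives 72.0 %, so we choose ash.

The forecast gave 57.3 % now, ash as best, 58 % after larch and 72.5 % after ash, a little above our figure, holding that “Heating cannot revive dead catalyst”.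

The flask gives 57.1 % now and ash as best, with 57.4 % after larch and 74.0 % after ash.

    catalyst intermediate A → free catalyst + target (k = 4.57 /min, Ea = 78.0 kJ/mol)
    second substrate + free catalyst ⇌ catalyst intermediate B (K = 20.0 /M, k = 326 /M/min, Ea = 51.0 kJ/mol, ΔH = −37.0 kJ/mol)
    starting material + free catalyst ⇌ catalyst intermediate A (K = 47.0 /M, k = 3280 /M/min, Ea = 44.0 kJ/mol, ΔH = −51.0 kJ/mol)
    catalyst intermediate B → spent catalyst (k = 0.0741 /min, Ea = 90.0 kJ/mol)
    catalyst intermediate B → free catalyst + second product (k = 2.39 /min, Ea = 94.0 kJ/mol)
    (constants at 60 °C)

At 5.00 h the flask holds 99.1 % of its catalyst as spent catalyst, and ash lifts the logarithm by 0.501 against our 0.424. We carry the same reach to the neighbouring flask charged with 2.5 × 10⁻⁴ M of free catalyst, all else held. Its logarithm should be 1.41, which means 75.6 % target. That flask ends with 99.3 % of its catalyst spent, 72 % of its second substrate left, and 78.0 % target.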